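**Retrosynthetic overview**
1. Target hydroquinone ⇐ quinone ⇐ 18,21-di-O-methyl macrolactam (oxidative demethylation, then dithionite). The 19-membered lactam is the last ring, closed at N–C1 from the seco amino acid.
2. C2=C3 (Z) ⇐ Still–Gennari olefination of a lactol. The lactol comes from a C3–C7 dihydropyranone made by an organocatalytic hetero-Diels–Alder reaction of the C7 (Z)-enal with a 1,1,4-trioxygenated diene; this sets C6 and C7 and locks C4=C5 as Z.
3. C8=C9 (Z) ⇐ Still–Gennari olefination of the C9 aldehyde; C10/C11 ⇐ (Z)-crotylboration of an α-aminoxy aldehyde; C12 ⇐ D-proline α-aminoxylation; C11 aldehyde ⇐ linear hydroformylation.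
4. C14/C15 ⇐ chiral-phosphoric-acid-catalysed (Z)-crotylboration of 2,5-dimethoxy-3-nitrobenzaldehyde (first stereocentres).
5. Ring order: arene (bought) → dihydropyranone (step 14, opened in step 16) → macrolactam (step 20).

Assumption: the target is taken exactly as its SMILES encodes it, i.e. 2Z,4Z,8Z and 6S,7S,10S,11R,12S,14S,15R (numbering: C1 = lactam carbonyl, C15 = benzylic carbon, C16–C21 = arene with N on C20 and oxygens on C18 and C21), and compound 1 is taken as a catalogue compound.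

**Route**

Step 1
Reactants: 1 2-hydroxy-5-methoxy-3-nitrobenzaldehyde
Product: 2 2,5-dimethoxy-3-nitrobenzaldehyde
Conditions: MeI, K2CO3, DMF, 23 °C
Reagents that add atoms: iodomethane CI
Why: Williamson O-methylation of the acidic nitrophenol (SN2), which installs the second arene methyl ether that the final oxidative demethylation removes.

Step 2
Reactants: 2 2,5-dimethoxy-3-nitrobenzaldehyde; 3 (Z)-crotylboronic acid pinacol ester
Product: 5 (1R,2S)-1-(2,5-dimethoxy-3-nitrophenyl)-2-methylbut-3-en-1-ol, via boronate ester 4 (not isolated)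
Conditions: (R)-TRIP [(R)-3,3'-bis(2,4,6-triisopropylphenyl)-1,1'-binaphthyl-2,2'-diyl hydrogen phosphate] (5 mol %), toluene, −30 °C; aq. NaHCO3 work-up
Reagents that add atoms: none
Why: Chiral-phosphoric-acid-catalysed crotylboration (Antilla type) through a chair Zimmerman–Traxler transition state in which the acid binds the boronate oxygen and the formyl hydrogen, so the (Z)-boronate gives the syn pair and the (R)-acid directs Re-face attack, setting C15 (R) and C14 (S) as the first stereocentres.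

Step 3
Reactants: 5 (1R,2S)-1-(2,5-dimethoxy-3-nitrophenyl)-2-methylbut-3-en-1-ol
Product: 6 1-[(1R,2S)-1-methoxy-2-methylbut-3-en-1-yl]-2,5-dimethoxy-3-nitrobenzene
Conditions: NaH, MeI, THF, 0 → 23 °C
Reagents that add atoms: iodomethane CI
Why: Williamson methylation of the benzylic alkoxide gives the C15 methyl ether without touching the stereocentres.

Step 4
Reactants: 6 1-[(1R,2S)-1-methoxy-2-methylbut-3-en-1-yl]-2,5-dimethoxy-3-nitrobenzene
Product: 7 (4S,5R)-5-(2,5-dimethoxy-3-nitrophenyl)-5-methoxy-4-methylpentanal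
Conditions: CO/H2 (1:1, 10 bar), Rh(acac)(CO)2 (1 mol %), BIPHEPHOS (3 mol %), toluene, 60 °C
Reagents that add atoms: carbon monoxide [C-]#[O+]
Why: Linear-selective rhodium-catalysed hydroformylation (bulky bisphosphite plus the allylic branch enforce anti-Markovnikov insertion) adds C11 as the aldehyde, and the nitro group is inert under these conditions.

Step 5
Reactants: 7 (4S,5R)-5-(2,5-dimethoxy-3-nitrophenyl)-5-methoxy-4-methylpentanal; 3 (Z)-crotylboronic acid pinacol ester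
Product: 10 (3S,4R,5S,7S,8R)-8-(2,5-dimethoxy-3-nitrophenyl)-8-methoxy-3,7-dimethyl-5-(phenylaminooxy)oct-1-en-4-ol, via aminoxy aldehyde 8 (not isolated), via boronate ester 9 (not isolated)
Conditions: D-proline (20 mol %), PhNO, CHCl3, 4 °C; then 3 (3 equiv), 0 → 23 °C; aq. work-up
Reagents that add atoms: nitrosobenzene O=Nc1ccccc1
Why: Proline-catalysed α-aminoxylation (O-selective nitroso aldol via the anti-enamine) sets C12 (S) with D-proline, and the α-oxygenated aldehyde then undergoes a chair crotylboration in which the (Z)-boronate gives the 10,11-syn pair and Felkin–Anh/Cornforth control by the C12 oxygen gives the 11,12-anti relation (C11 R, C10 S).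

Step 6
Reactants: 10 (3S,4R,5S,7S,8R)-8-(2,5-dimethoxy-3-nitrophenyl)-8-methoxy-3,7-dimethyl-5-(phenylaminooxy)oct-1-en-4-ol
Product: 11 (3S,4R,5S,7S,8R)-8-(2,5-dimethoxy-3-nitrophenyl)-8-methoxy-3,7-dimethyloct-1-ene-4,5-diol
Conditions: CuSO4·5H2O (30 mol %), MeOH, 0 → 23 °C
Reagents that add atoms: none
Why: Copper-catalysed N–O bond cleavage of the O-alkyl-N-phenylhydroxylamine frees the C12 hydroxyl without reducing the nitroarene or the alkene.

Step 7
Reactants: 11 (3S,4R,5S,7S,8R)-8-(2,5-dimethoxy-3-nitrophenyl)-8-methoxy-3,7-dimethyloct-1-ene-4,5-diol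
Product: 12 2,5-dimethoxy-3-nitro-1-[(1R,2S,4S,5R,6S)-1,4,5-trimethoxy-2,6-dimethyloct-7-en-1-yl]benzene
Conditions: NaH, MeI, THF/DMF, 0 → 23 °C
Reagents that add atoms: iodomethane CI
Why: Double Williamson methylation installs the C11 and C12 methyl ethers in one operation.

Step 8
Reactants: 12 2,5-dimethoxy-3-nitro-1-[(1R,2S,4S,5R,6S)-1,4,5-trimethoxy-2,6-dimethyloct-7-en-1-yl]benzene
Product: 14 (2R,3R,4S,6S,7R)-7-(2,5-dimethoxy-3-nitrophenyl)-3,4,7-trimethoxy-2,6-dimethylheptanal, via ozonide 13 (not isolated)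
Conditions: O3, CH2Cl2, −78 °C; then PPh3, −78 → 23 °C
Reagents that add atoms: ozone [O-][O+]=O
Why: Ozonolysis with reductive work-up cleaves only the terminal alkene (the nitro-deactivated arene is slow to react) and gives the C9 aldehyde, which is used at once to avoid epimerisation at C10.

Step 9
Reactants: 14 (2R,3R,4S,6S,7R)-7-(2,5-dimethoxy-3-nitrophenyl)-3,4,7-trimethoxy-2,6-dimethylheptanal; 15 ethyl 2-[bis(2,2,2-trifluoroethoxy)phosphoryl]propanoate
Product: 16 ethyl (2Z,4S,5R,6S,8S,9R)-9-(2,5-dimethoxy-3-nitrophenyl)-5,6,9-trimethoxy-2,4,8-trimethylnon-2-enoate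
Conditions: KN(SiMe3)2, 18-crown-6, THF, −78 °C
Reagents that add atoms: none
Why: Still–Gennari modification of the Horner–Wadsworth–Emmons reaction, in which the electron-poor phosphonate collapses irreversibly from the kinetic syn oxaphosphetane, gives the trisubstituted C8=C9 alkene with C7 cis to C10 (Z).

Step 10
Reactants: 16 ethyl (2Z,4S,5R,6S,8S,9R)-9-(2,5-dimethoxy-3-nitrophenyl)-5,6,9-trimethoxy-2,4,8-trimethylnon-2-enoate
Product: 17 (2Z,4S,5R,6S,8S,9R)-9-(2,5-dimethoxy-3-nitrophenyl)-5,6,9-trimethoxy-2,4,8-trimethylnon-2-en-1-ol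
Conditions: i-Bu2AlH (2.5 equiv), CH2Cl2, −78 °C; aq. KNaC4H4O6
Reagents that add atoms: none
Why: 1,2-Reduction of the enoate by i-Bu2AlH at low temperature gives the allylic alcohol with the alkene geometry and the nitro group intact.

Step 11
Reactants: 17 (2Z,4S,5R,6S,8S,9R)-9-(2,5-dimethoxy-3-nitrophenyl)-5,6,9-trimethoxy-2,4,8-trimethylnon-2-en-1-ol
Product: 18 (2Z,4S,5R,6S,8S,9R)-9-(2,5-dimethoxy-3-nitrophenyl)-5,6,9-trimethoxy-2,4,8-trimethylnon-2-enal
Conditions: Dess–Martin periodinane, NaHCO3, CH2Cl2, 0 °C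
Reagents that add atoms: none
Why: Buffered Dess–Martin oxidation gives the (Z)-enal under neutral conditions, which avoids Z to E isomerisation.

Step 12
Reactants: 19 methoxyacetaldehyde; 20 methyl 2-[bis(2,2,2-trifluoroethoxy)phosphoryl]acetate
Product: 21 methyl (2Z)-4-methoxybut-2-enoate
Conditions: KN(SiMe3)2, 18-crown-6, THF, −78 °C
Reagents that add atoms: none
Why: Still–Gennari olefination gives the (Z)-enoate, the geometry needed for the next step.

Step 13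
Reactants: 21 methyl (2Z)-4-methoxybut-2-enoate
Product: 22 tert-butyl{[(1Z,3E)-1,4-dimethoxybuta-1,3-dien-1-yl]oxy}dimethylsilane
Conditions: LiN(i-Pr)2, THF/DMPU, −78 °C; then t-BuMe2SiCl, −78 → 0 °C
Reagents that add atoms: tert-butyldimethylsilyl chloride CC(C)(C)[Si](C)(C)Cl
Why: Kinetic γ-deprotonation and O-silylation (vinylketene silyl acetal formation), where allylic 1,3-strain with the cis ester of the (Z)-enoate turns the methoxy group outward so the new C3=C4 bond is E, the geometry a concerted cycloaddition needs.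

Step 14
Reactants: 18 (2Z,4S,5R,6S,8S,9R)-9-(2,5-dimethoxy-3-nitrophenyl)-5,6,9-trimethoxy-2,4,8-trimethylnon-2-enal; 22 tert-butyl{[(1Z,3E)-1,4-dimethoxybuta-1,3-dien-1-yl]oxy}dimethylsilane
Product: 24 (5S,6S)-6-[(2Z,4S,5R,6S,8S,9R)-9-(2,5-dimethoxy-3-nitrophenyl)-5,6,9-trimethoxy-4,8-dimethylnon-2-en-2-yl]-5-methoxy-5,6-dihydro-2H-pyran-2-one, via orthoester cycloadduct 23 (not isolated)
Conditions: (4S,5S)-2,2-dimethyl-α,α,α',α'-tetra(1-naphthyl)-1,3-dioxolane-4,5-dimethanol (1-naphthyl-TADDOL, 20 mol %), 22 (2.5 equiv), toluene, −40 °C; then CF3CO2H (cat.), CH2Cl2, 0 °C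
Reagents that add atoms: none
Why: Proposed new method: a hydrogen-bond-catalysed, endo-selective hetero-Diels–Alder reaction of a 1,1,4-trioxygenated vinylketene silyl acetal with a trisubstituted (Z)-enal, in which the TADDOL hydroxyl activates the formyl oxygen by a single hydrogen bond, the ketene-acetal end makes the methoxy-bearing diene terminus the nucleophile so that C6–C7 forms first in an asynchronous concerted transition state that requires the s-cis diene (hence the ring-locked 4Z alkene), the outside 3E methoxy group and the endo alkenyl residue give the cis lactone (C6 S, C7 S by Re-face attack, the catalyst enantiomer being chosen by analogy and to be confirmed on a model enal), and acid then expels the silyl methyl ether from the orthoester; the closest known reaction type is the TADDOL-catalysed hetero-Diels–Alder reaction of Brassard's and Rawal's dienes with aldehydes, not yet shown for a 4-alkoxy diene or a (Z)-enal.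

Step 15
Reactants: 24 (5S,6S)-6-[(2Z,4S,5R,6S,8S,9R)-9-(2,5-dimethoxy-3-nitrophenyl)-5,6,9-trimethoxy-4,8-dimethylnon-2-en-2-yl]-5-methoxy-5,6-dihydro-2H-pyran-2-one
Product: 25 (2RS,5S,6S)-6-[(2Z,4S,5R,6S,8S,9R)-9-(2,5-dimethoxy-3-nitrophenyl)-5,6,9-trimethoxy-4,8-dimethylnon-2-en-2-yl]-5-methoxy-5,6-dihydro-2H-pyran-2-ol
Conditions: i-Bu2AlH (1.1 equiv), CH2Cl2, −78 °C; aq. KNaC4H4O6
Reagents that add atoms: none
Why: Partial reduction of the unsaturated δ-lactone stops at the tetrahedral aluminium hemiacetal at −78 °C and gives the lactol, a masked (Z)-enal at C3.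

Step 16
Reactants: 25 (2RS,5S,6S)-6-[(2Z,4S,5R,6S,8S,9R)-9-(2,5-dimethoxy-3-nitrophenyl)-5,6,9-trimethoxy-4,8-dimethylnon-2-en-2-yl]-5-methoxy-5,6-dihydro-2H-pyran-2-ol; 15 ethyl 2-[bis(2,2,2-trifluoroethoxy)phosphoryl]propanoate
Product: 26 ethyl (2Z,4Z,6S,7S,8Z,10S,11R,12S,14S,15R)-15-(2,5-dimethoxy-3-nitrophenyl)-7-hydroxy-6,11,12,15-tetramethoxy-2,8,10,14-tetramethylpentadeca-2,4,8-trienoate
Conditions: 15 (3 equiv), KN(SiMe3)2, 18-crown-6, THF, −78 °C; NH4Cl quench at −78 °C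
Reagents that add atoms: none
Why: Still–Gennari olefination on the open hydroxy-enal form of the lactol forms C2=C3 as Z while the ring-derived C4=C5 stays Z, and the cold quench limits oxa-Michael closure of the freed C7 alkoxide.

Step 17
Reactants: 26 ethyl (2Z,4Z,6S,7S,8Z,10S,11R,12S,14S,15R)-15-(2,5-dimethoxy-3-nitrophenyl)-7-hydroxy-6,11,12,15-tetramethoxy-2,8,10,14-tetramethylpentadeca-2,4,8-trienoate
Product: 28 ethyl (2Z,4Z,6S,7S,8Z,10S,11R,12S,14S,15R)-7-(carbamoyloxy)-15-(2,5-dimethoxy-3-nitrophenyl)-6,11,12,15-tetramethoxy-2,8,10,14-tetramethylpentadeca-2,4,8-trienoate, via trichloroacetyl carbamate 27 (not isolated)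
Conditions: Cl3CC(O)NCO, CH2Cl2, 0 °C; then K2CO3, MeOH, 0 °C
Reagents that add atoms: trichloroacetyl isocyanate O=C=NC(=O)C(Cl)(Cl)Cl
Why: Kočovský carbamoylation (addition of the alcohol to the acyl isocyanate, then methanolysis of the trichloroacetyl group) caps C7 with retention before any free amine is present.

Step 18
Reactants: 28 ethyl (2Z,4Z,6S,7S,8Z,10S,11R,12S,14S,15R)-7-(carbamoyloxy)-15-(2,5-dimethoxy-3-nitrophenyl)-6,11,12,15-tetramethoxy-2,8,10,14-tetramethylpentadeca-2,4,8-trienoate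
Product: 29 ethyl (2Z,4Z,6S,7S,8Z,10S,11R,12S,14S,15R)-15-(3-amino-2,5-dimethoxyphenyl)-7-(carbamoyloxy)-6,11,12,15-tetramethoxy-2,8,10,14-tetramethylpentadeca-2,4,8-trienoate
Conditions: Fe powder, NH4Cl, EtOH/H2O, 70 °C
Reagents that add atoms: none
Why: Béchamp-type nitro reduction by iron under near-neutral conditions gives the aniline and leaves the dienoate, the carbamate and the alkenes alone.

Step 19
Reactants: 29 ethyl (2Z,4Z,6S,7S,8Z,10S,11R,12S,14S,15R)-15-(3-amino-2,5-dimethoxyphenyl)-7-(carbamoyloxy)-6,11,12,15-tetramethoxy-2,8,10,14-tetramethylpentadeca-2,4,8-trienoate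
Product: 30 (2Z,4Z,6S,7S,8Z,10S,11R,12S,14S,15R)-15-(3-amino-2,5-dimethoxyphenyl)-7-(carbamoyloxy)-6,11,12,15-tetramethoxy-2,8,10,14-tetramethylpentadeca-2,4,8-trienoic acid
Conditions: LiOH·H2O, THF/MeOH/H2O, 23 °C; then 1 M HCl to pH 5
Reagents that add atoms: lithium hydroxide [Li+].[OH-]
Why: Saponification of the ethyl ester at room temperature, under which the primary carbamate is stable.

Step 20
Reactants: 30 (2Z,4Z,6S,7S,8Z,10S,11R,12S,14S,15R)-15-(3-amino-2,5-dimethoxyphenyl)-7-(carbamoyloxy)-6,11,12,15-tetramethoxy-2,8,10,14-tetramethylpentadeca-2,4,8-trienoic acid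
Product: 31 18,21-di-O-methyl ether of target 33 (19-membered lactam closed between N and C1)
Conditions: bis(2-oxo-3-oxazolidinyl)phosphinic chloride (BOP-Cl), i-Pr2NEt, toluene (0.001 M), 85 °C
Reagents that add atoms: none
Why: Macrolactamisation through the mixed phosphinic anhydride at high dilution, the method proven for geldanamycin-type seco amino acids, with no stereocentre touched.

Step 21
Reactants: 31 18,21-di-O-methyl ether of target 33
Product: 33 target CNP0109452.1 (2Z,4Z,8Z; 6S,7S,10S,11R,12S,14S,15R), via quinone 32 (not isolated)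
Conditions: (NH4)2Ce(NO3)6, MeCN/H2O, −10 °C; then aq. Na2S2O4, EtOAc, 23 °C, argon
Reagents that add atoms: water O
Why: Oxidative demethylation of the para-dimethoxyarene by ceric ammonium nitrate (water supplies both quinone oxygens) followed by dithionite reduction of the quinone gives the hydroquinone, the usual last-stage sequence for benzoquinone ansamycins.

**Compound list**
1 | 2-hydroxy-5-methoxy-3-nitrobenzaldehyde | O=Cc1cc(OC)cc([N+](=O)[O-])c1O | starting material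
2 | 2,5-dimethoxy-3-nitrobenzaldehyde | O=Cc1cc(OC)cc([N+](=O)[O-])c1OC | intermediate
3 | (Z)-crotylboronic acid pinacol ester | C/C=C\CB1OC(C)(C)C(C)(C)O1 | starting material
4 | pinacol boronate ester of alcohol 5 (not isolated) | O=[N+]([O-])c1cc(OC)cc(c1OC)[C@H](OB2OC(C)(C)C(C)(C)O2)[C@@H](C)C=C | intermediate
5 | (1R,2S)-1-(2,5-dimethoxy-3-nitrophenyl)-2-methylbut-3-en-1-ol | O=[N+]([O-])c1cc(OC)cc(c1OC)[C@H](O)[C@@H](C)C=C | intermediate
6 | 1-[(1R,2S)-1-methoxy-2-methylbut-3-en-1-yl]-2,5-dimethoxy-3-nitrobenzene | O=[N+]([O-])c1cc(OC)cc(c1OC)[C@H](OC)[C@@H](C)C=C | intermediate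
7 | (4S,5R)-5-(2,5-dimethoxy-3-nitrophenyl)-5-methoxy-4-methylpentanal | O=[N+]([O-])c1cc(OC)cc(c1OC)[C@H](OC)[C@@H](C)CCC=O | intermediate
8 | (2S,4S,5R)-5-(2,5-dimethoxy-3-nitrophenyl)-5-methoxy-4-methyl-2-(phenylaminooxy)pentanal (not isolated) | O=[N+]([O-])c1cc(OC)cc(c1OC)[C@H](OC)[C@@H](C)C[C@H](ONc2ccccc2)C=O | intermediate
9 | pinacol boronate ester of alcohol 10 (not isolated) | O=[N+]([O-])c1cc(OC)cc(c1OC)[C@H](OC)[C@@H](C)C[C@H](ONc2ccccc2)[C@H](OB3OC(C)(C)C(C)(C)O3)[C@@H](C)C=C | intermediate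
10 | (3S,4R,5S,7S,8R)-8-(2,5-dimethoxy-3-nitrophenyl)-8-methoxy-3,7-dimethyl-5-(phenylaminooxy)oct-1-en-4-ol | O=[N+]([O-])c1cc(OC)cc(c1OC)[C@H](OC)[C@@H](C)C[C@H](ONc2ccccc2)[C@H](O)[C@@H](C)C=C | intermediate
11 | (3S,4R,5S,7S,8R)-8-(2,5-dimethoxy-3-nitrophenyl)-8-methoxy-3,7-dimethyloct-1-ene-4,5-diol | O=[N+]([O-])c1cc(OC)cc(c1OC)[C@H](OC)[C@@H](C)C[C@H](O)[C@H](O)[C@@H](C)C=C | intermediate
12 | 2,5-dimethoxy-3-nitro-1-[(1R,2S,4S,5R,6S)-1,4,5-trimethoxy-2,6-dimethyloct-7-en-1-yl]benzene | O=[N+]([O-])c1cc(OC)cc(c1OC)[C@H](OC)[C@@H](C)C[C@H](OC)[C@H](OC)[C@@H](C)C=C | intermediate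
13 | 1,2,4-trioxolane (ozonide) of alkene 12, mixture at the ring carbon (not isolated) | O=[N+]([O-])c1cc(OC)cc(c1OC)[C@H](OC)[C@@H](C)C[C@H](OC)[C@H](OC)[C@@H](C)C2OCOO2 | intermediate
14 | (2R,3R,4S,6S,7R)-7-(2,5-dimethoxy-3-nitrophenyl)-3,4,7-trimethoxy-2,6-dimethylheptanal | O=[N+]([O-])c1cc(OC)cc(c1OC)[C@H](OC)[C@@H](C)C[C@H](OC)[C@H](OC)[C@@H](C)C=O | intermediate
15 | ethyl 2-[bis(2,2,2-trifluoroethoxy)phosphoryl]propanoate (racemate; the α-centre is planarised on deprotonation) | CCOC(=O)C(C)P(=O)(OCC(F)(F)F)OCC(F)(F)F | starting material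
16 | ethyl (2Z,4S,5R,6S,8S,9R)-9-(2,5-dimethoxy-3-nitrophenyl)-5,6,9-trimethoxy-2,4,8-trimethylnon-2-enoate | O=[N+]([O-])c1cc(OC)cc(c1OC)[C@H](OC)[C@@H](C)C[C@H](OC)[C@H](OC)[C@@H](C)/C=C(C)\C(=O)OCC | intermediate
17 | (2Z,4S,5R,6S,8S,9R)-9-(2,5-dimethoxy-3-nitrophenyl)-5,6,9-trimethoxy-2,4,8-trimethylnon-2-en-1-ol | O=[N+]([O-])c1cc(OC)cc(c1OC)[C@H](OC)[C@@H](C)C[C@H](OC)[C@H](OC)[C@@H](C)/C=C(C)\CO | intermediate
18 | (2Z,4S,5R,6S,8S,9R)-9-(2,5-dimethoxy-3-nitrophenyl)-5,6,9-trimethoxy-2,4,8-trimethylnon-2-enal | O=[N+]([O-])c1cc(OC)cc(c1OC)[C@H](OC)[C@@H](C)C[C@H](OC)[C@H](OC)[C@@H](C)/C=C(C)\C=O | intermediate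
19 | methoxyacetaldehyde | COCC=O | starting material
20 | methyl 2-[bis(2,2,2-trifluoroethoxy)phosphoryl]acetate | COC(=O)CP(=O)(OCC(F)(F)F)OCC(F)(F)F | starting material
21 | methyl (2Z)-4-methoxybut-2-enoate | COC/C=C\C(=O)OC | intermediate
22 | tert-butyl{[(1Z,3E)-1,4-dimethoxybuta-1,3-dien-1-yl]oxy}dimethylsilane | CO/C=C/C=C(/OC)O[Si](C)(C)C(C)(C)C | intermediate
23 | 2-(tert-butyldimethylsilyloxy)-2-methoxy orthoester form of lactone 24, mixture at C2 of the pyran (not isolated) | O=[N+]([O-])c1cc(OC)cc(c1OC)[C@H](OC)[C@@H](C)C[C@H](OC)[C@H](OC)[C@@H](C)/C=C(C)\[C@@H]2OC(OC)(O[Si](C)(C)C(C)(C)C)C=C[C@@H]2OC | intermediate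
24 | (5S,6S)-6-[(2Z,4S,5R,6S,8S,9R)-9-(2,5-dimethoxy-3-nitrophenyl)-5,6,9-trimethoxy-4,8-dimethylnon-2-en-2-yl]-5-methoxy-5,6-dihydro-2H-pyran-2-one | O=[N+]([O-])c1cc(OC)cc(c1OC)[C@H](OC)[C@@H](C)C[C@H](OC)[C@H](OC)[C@@H](C)/C=C(C)\[C@@H]2OC(=O)C=C[C@@H]2OC | intermediate
25 | (2RS,5S,6S)-6-[(2Z,4S,5R,6S,8S,9R)-9-(2,5-dimethoxy-3-nitrophenyl)-5,6,9-trimethoxy-4,8-dimethylnon-2-en-2-yl]-5-methoxy-5,6-dihydro-2H-pyran-2-ol (anomer mixture) | O=[N+]([O-])c1cc(OC)cc(c1OC)[C@H](OC)[C@@H](C)C[C@H](OC)[C@H](OC)[C@@H](C)/C=C(C)\[C@@H]2OC(O)C=C[C@@H]2OC | intermediate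
26 | ethyl (2Z,4Z,6S,7S,8Z,10S,11R,12S,14S,15R)-15-(2,5-dimethoxy-3-nitrophenyl)-7-hydroxy-6,11,12,15-tetramethoxy-2,8,10,14-tetramethylpentadeca-2,4,8-trienoate | O=[N+]([O-])c1cc(OC)cc(c1OC)[C@H](OC)[C@@H](C)C[C@H](OC)[C@H](OC)[C@@H](C)/C=C(C)\[C@H](O)[C@@H](OC)/C=C\C=C(C)/C(=O)OCC | intermediate
27 | O7-(trichloroacetylcarbamoyl) derivative of 26 (not isolated) | O=[N+]([O-])c1cc(OC)cc(c1OC)[C@H](OC)[C@@H](C)C[C@H](OC)[C@H](OC)[C@@H](C)/C=C(C)\[C@H](OC(=O)NC(=O)C(Cl)(Cl)Cl)[C@@H](OC)/C=C\C=C(C)/C(=O)OCC | intermediate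
28 | ethyl (2Z,4Z,6S,7S,8Z,10S,11R,12S,14S,15R)-7-(carbamoyloxy)-15-(2,5-dimethoxy-3-nitrophenyl)-6,11,12,15-tetramethoxy-2,8,10,14-tetramethylpentadeca-2,4,8-trienoate | O=[N+]([O-])c1cc(OC)cc(c1OC)[C@H](OC)[C@@H](C)C[C@H](OC)[C@H](OC)[C@@H](C)/C=C(C)\[C@H](OC(N)=O)[C@@H](OC)/C=C\C=C(C)/C(=O)OCC | intermediate
29 | ethyl (2Z,4Z,6S,7S,8Z,10S,11R,12S,14S,15R)-15-(3-amino-2,5-dimethoxyphenyl)-7-(carbamoyloxy)-6,11,12,15-tetramethoxy-2,8,10,14-tetramethylpentadeca-2,4,8-trienoate | Nc1cc(OC)cc(c1OC)[C@H](OC)[C@@H](C)C[C@H](OC)[C@H](OC)[C@@H](C)/C=C(C)\[C@H](OC(N)=O)[C@@H](OC)/C=C\C=C(C)/C(=O)OCC | intermediate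
30 | (2Z,4Z,6S,7S,8Z,10S,11R,12S,14S,15R)-15-(3-amino-2,5-dimethoxyphenyl)-7-(carbamoyloxy)-6,11,12,15-tetramethoxy-2,8,10,14-tetramethylpentadeca-2,4,8-trienoic acid | Nc1cc(OC)cc(c1OC)[C@H](OC)[C@@H](C)C[C@H](OC)[C@H](OC)[C@@H](C)/C=C(C)\[C@H](OC(N)=O)[C@@H](OC)/C=C\C=C(C)/C(=O)O | intermediate
31 | 18,21-di-O-methyl ether of target 33 (19-membered lactam, N–C1 closed) | CO[C@H]1[C@@H](OC)C[C@H](C)[C@@H](OC)c2cc(OC)cc(c2OC)NC(=O)/C(C)=C\C=C/[C@H](OC)[C@@H](OC(N)=O)/C(C)=C\[C@@H]1C | intermediate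
32 | 18,21-benzoquinone corresponding to target 33 (not isolated) | CO[C@H]1[C@@H](OC)C[C@H](C)[C@@H](OC)C2=CC(=O)C=C(C2=O)NC(=O)/C(C)=C\C=C/[C@H](OC)[C@@H](OC(N)=O)/C(C)=C\[C@@H]1C | intermediate
33 | CNP0109452.1: (2Z,4Z,8Z)-7-carbamoyloxy-18,21-dihydroxy-6,11,12,15-tetramethoxy-2,8,10,14-tetramethyl ansa lactam, 6S,7S,10S,11R,12S,14S,15R | CO[C@H]1[C@@H](OC)C[C@H](C)[C@@H](OC)c2cc(O)cc(c2O)NC(=O)/C(C)=C\C=C/[C@H](OC)[C@@H](OC(N)=O)/C(C)=C\[C@@H]1C | target

**Step count and risks**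
Total step count: 21. Longest linear sequence: 19 (steps 1–11 and 14–21; steps 12–13 make the diene).

The three steps most likely to fail:

Step 5 (one-pot aminoxylation and crotylboration). The α-aminoxy aldehyde is unstable, and proline can trigger its self-aldol while the crotylboration runs. The fallback sets out from 7 and separates the two events with an isolable α-oxygenated aldehyde. α-Benzoyloxylation with benzoyl peroxide and (S)-2-(triphenylmethyl)pyrrolidine (10 mol %, THF, 0 °C) gives the α-benzoyloxy aldehyde F1. (R)-TRIP-catalysed crotylboration with 3 (toluene, −30 °C; catalyst and Felkin control matched) gives, by way of the boronate ester F2, the hydroxy benzoate F3. K2CO3 in MeOH removes the benzoate and the route is rejoined at diol 11.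

Step 14 (the new hetero-Diels–Alder reaction). The hindered, conjugated (Z)-enal may be too unreactive under hydrogen-bond catalysis, and the endo and facial selectivities are untested. The fallback uses known chemistry and sets out from 18. Allyl methyl ether is lithiated (s-BuLi, THF, −78 °C) and borylated with 2-isopropoxy-4,4,5,5-tetramethyl-1,3,2-dioxaborolane to give (Z)-γ-methoxyallylboronic acid pinacol ester F4. (R)-TRIP-catalysed alkoxyallylboration of 18 with F4 gives, by way of the boronate ester F5, the syn methoxy homoallylic alcohol F6. Acryloyl chloride and i-Pr2NEt give the acrylate F7. Ring-closing metathesis with the second-generation Grubbs catalyst (CH2Cl2, 40 °C) closes the dihydropyranone and the route is rejoined at lactone 24.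

Step 16 (Still–Gennari olefination on the lactol). The freed C7 alkoxide can add back to the new dienoate (oxa-Michael), and the transient (Z)-hydroxy enal can isomerise. The fallback sets out from 24 and caps C7 before the olefination. Me3Al and MeNHOMe·HCl open the lactone to the (Z)-hydroxy Weinreb amide F8. Cl3CC(O)NCO gives the trichloroacetyl carbamate F9, which K2CO3 in MeOH converts to the carbamate Weinreb amide F10. i-Bu2AlH at −78 °C gives the carbamate (Z)-enal F11. Still–Gennari olefination of F11 with 15 gives the carbamate dienoate and the route is rejoined at 28.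

**Further compounds**
F1 | step 5 | (2S,4S,5R)-5-(2,5-dimethoxy-3-nitrophenyl)-5-methoxy-4-methyl-1-oxopentan-2-yl benzoate | O=[N+]([O-])c1cc(OC)cc(c1OC)[C@H](OC)[C@@H](C)C[C@H](OC(=O)c2ccccc2)C=O
F2 | step 5 | pinacol boronate ester of F3 (not isolated) | O=[N+]([O-])c1cc(OC)cc(c1OC)[C@H](OC)[C@@H](C)C[C@H](OC(=O)c2ccccc2)[C@H](OB3OC(C)(C)C(C)(C)O3)[C@@H](C)C=C
F3 | step 5 | (3S,4R,5S,7S,8R)-8-(2,5-dimethoxy-3-nitrophenyl)-4-hydroxy-8-methoxy-3,7-dimethyloct-1-en-5-yl benzoate | O=[N+]([O-])c1cc(OC)cc(c1OC)[C@H](OC)[C@@H](C)C[C@H](OC(=O)c2ccccc2)[C@H](O)[C@@H](C)C=C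
F4 | step 14 | 2-[(2Z)-3-methoxyprop-2-en-1-yl]-4,4,5,5-tetramethyl-1,3,2-dioxaborolane | CO/C=C\CB1OC(C)(C)C(C)(C)O1
F5 | step 14 | pinacol boronate ester of F6 (not isolated) | O=[N+]([O-])c1cc(OC)cc(c1OC)[C@H](OC)[C@@H](C)C[C@H](OC)[C@H](OC)[C@@H](C)/C=C(C)\[C@H](OB2OC(C)(C)C(C)(C)O2)[C@@H](OC)C=C
F6 | step 14 | (3S,4S,5Z,7S,8R,9S,11S,12R)-12-(2,5-dimethoxy-3-nitrophenyl)-3,8,9,12-tetramethoxy-5,7,11-trimethyldodeca-1,5-dien-4-ol | O=[N+]([O-])c1cc(OC)cc(c1OC)[C@H](OC)[C@@H](C)C[C@H](OC)[C@H](OC)[C@@H](C)/C=C(C)\[C@H](O)[C@@H](OC)C=C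
F7 | step 14 | (3S,4S,5Z,7S,8R,9S,11S,12R)-12-(2,5-dimethoxy-3-nitrophenyl)-3,8,9,12-tetramethoxy-5,7,11-trimethyldodeca-1,5-dien-4-yl prop-2-enoate | O=[N+]([O-])c1cc(OC)cc(c1OC)[C@H](OC)[C@@H](C)C[C@H](OC)[C@H](OC)[C@@H](C)/C=C(C)\[C@H](OC(=O)C=C)[C@@H](OC)C=C
F8 | step 16 | (2Z,4S,5S,6Z,8S,9R,10S,12S,13R)-13-(2,5-dimethoxy-3-nitrophenyl)-5-hydroxy-N,4,9,10,13-pentamethoxy-N,6,8,12-tetramethyltrideca-2,6-dienamide | O=[N+]([O-])c1cc(OC)cc(c1OC)[C@H](OC)[C@@H](C)C[C@H](OC)[C@H](OC)[C@@H](C)/C=C(C)\[C@H](O)[C@@H](OC)/C=C\C(=O)N(C)OC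
F9 | step 16 | O5-(trichloroacetylcarbamoyl) derivative of F8 (not isolated) | O=[N+]([O-])c1cc(OC)cc(c1OC)[C@H](OC)[C@@H](C)C[C@H](OC)[C@H](OC)[C@@H](C)/C=C(C)\[C@H](OC(=O)NC(=O)C(Cl)(Cl)Cl)[C@@H](OC)/C=C\C(=O)N(C)OC
F10 | step 16 | O5-carbamoyl derivative of F8 (carbamate Weinreb amide) | O=[N+]([O-])c1cc(OC)cc(c1OC)[C@H](OC)[C@@H](C)C[C@H](OC)[C@H](OC)[C@@H](C)/C=C(C)\[C@H](OC(N)=O)[C@@H](OC)/C=C\C(=O)N(C)OC
F11 | step 16 | (2Z,4S,5S,6Z,8S,9R,10S,12S,13R)-13-(2,5-dimethoxy-3-nitrophenyl)-4,9,10,13-tetramethoxy-6,8,12-trimethyl-1-oxotrideca-2,6-dien-5-yl carbamate | O=[N+]([O-])c1cc(OC)cc(c1OC)[C@H](OC)[C@@H](C)C[C@H](OC)[C@H](OC)[C@@H](C)/C=C(C)\[C@H](OC(N)=O)[C@@H](OC)/C=C\C=O
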